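**Retrosynthetic overview**
1. The ε-lactone (last ring) and the C11 acetate come from one C–O/C–O event: acetate-relayed opening of an (11R,12R)-epoxide with acyl transfer from a mixed anhydride.
2. The tetrahydrofuran (second ring) comes from 5-exo opening of a (7R,8R)-epoxide by the tertiary C4 hydroxyl after a hydroxyl-directed epoxidation.
3. The 14-membered carbocycle (first ring) comes from an intramolecular Nozaki–Hiyama–Kishi coupling (C3–C4); directed epoxidation and hydride opening then give the 3,4-diol.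
4. C1 is set by an organocatalytic malonate Michael addition to an enal; malonate plus CH2O later gives the α-methylene acid.
5. Carbon sources: (5E,9E)-farnesylacetone (C4–C14, C1), Ph3P=CHCHO (C2, C3), dibenzyl malonate (C15, C17), CH2O (C16).

Assumption: isomerically pure (5E,9E)-farnesylacetone is taken as a purchasable commodity ketone; atom labels C1–C17 follow the cembrane numbering of the target in every compound.

**Step 1**
Reactants: 1 (5E,9E)-farnesylacetone
Product: 3 (5E,9E)-13,14-epoxyfarnesylacetone (racemic at the oxirane CH), via terminal bromohydrin 2 (not isolated)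
Conditions: NBS, THF/H2O, 0 °C; then K2CO3, MeOH, rt
Reagents that add atoms: water, O
Why: Van Tamelen bromohydrin formation is selective for the terminal trisubstituted olefin and base closes the epoxide, whose stereocentre is destroyed in step 3.

**Step 2**
Reactants: 3 (5E,9E)-13,14-epoxyfarnesylacetone
Product: 4 (5E,9E)-13,14-epoxy-6,10,14-trimethylpentadeca-1,5,9-trien-2-yl triflate
Conditions: LiN(iPr)2, THF, −78 °C; then PhNTf2, −78 → 0 °C
Reagents that add atoms: N-phenylbis(trifluoromethanesulfonimide), O=S(=O)(N(c1ccccc1)S(=O)(=O)C(F)(F)F)C(F)(F)F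
Why: Kinetic enolisation at the methyl group and O-sulfonylation give the 2-triflyloxy-1-alkene needed for the later chromium coupling, the epoxide being inert at −78 °C.

**Step 3**
Reactants: 4 epoxy enol triflate
Product: 5 (4E,8E)-4,8-dimethyl-12-(triflyloxy)trideca-4,8,12-trienal
Conditions: H5IO6, THF/Et2O, 0 °C
Reagents that add atoms: none
Why: Periodic acid hydrolyses the epoxide and cleaves the glycol (Malaprade cleavage) to the aldehyde that becomes C1, leaving the olefins and the vinyl triflate untouched.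

**Step 4**
Reactants: 5 trienal triflate; 6 (formylmethylene)triphenylphosphorane
Product: 7 (2E,6E,10E)-6,10-dimethyl-14-(triflyloxy)pentadeca-2,6,10,14-tetraenal
Conditions: toluene, 80 °C
Reagents that add atoms: none
Why: Wittig reaction of the stabilised formyl ylide adds C2 and C3 as an (E)-enal and stops after one homologation.

**Step 5**
Reactants: 7 (E)-enal; 8 dibenzyl malonate
Product: 9 dibenzyl 2-[(3R,6E,10E)-6,10-dimethyl-1-oxo-14-(triflyloxy)pentadeca-6,10,14-trien-3-yl]malonate (C1 = R)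
Conditions: (S)-2-{bis[3,5-bis(trifluoromethyl)phenyl](trimethylsilyloxy)methyl}pyrrolidine (10 mol %), EtOH, 0 °C
Reagents that add atoms: none
Why: Jørgensen–Hayashi iminium-catalysed Michael addition, in which the bulky diarylsilyloxymethyl group shields one face of the (E)-iminium ion so the malonate adds to C1 from the open face and sets 1R (the antipodal catalyst gives 1S).

**Step 6**
Reactants: 9 Michael adduct
Product: 10 dibenzyl 2-[(1R,3R,7E,11E)-3-hydroxy-8,12-dimethyl-4-methylidenecyclotetradeca-7,11-dien-1-yl]malonate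
Conditions: CrCl2 (6 equiv), NiCl2 (5 mol %), Kishi (S)-oxazoline–sulfonamide ligand, Et3N, THF, rt, 2 mM
Reagents that add atoms: none
Why: Nozaki–Hiyama–Kishi reaction, in which the nickel-generated alkenylchromium species adds only to the aldehyde under high dilution to close the 14-membered ring at C3–C4, the chiral sulfonamide ligand on chromium setting 3R.

**Step 7**
Reactants: 10 macrocyclic allylic alcohol
Product: 11 (1R,3R,4S)-spiro-epoxide of 10 (oxirane on C4 and the former methylidene carbon; erythro epoxy alcohol)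
Conditions: VO(acac)2 (5 mol %), t-BuOOH, CH2Cl2, 0 °C
Reagents that add atoms: tert-butyl hydroperoxide, CC(C)(C)OO
Why: Hydroxyl-directed vanadium epoxidation of the 1,1-disubstituted allylic alcohol goes through the conformer that minimises A(1,2) strain and gives the erythro epoxy alcohol (4S), while the undirected trisubstituted olefins do not react.

**Step 8**
Reactants: 11 spiro-epoxy alcohol
Product: 12 dibenzyl 2-[(1R,3R,4R,7E,11E)-3,4-dihydroxy-4,8,12-trimethylcyclotetradeca-7,11-dien-1-yl]malonate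
Conditions: LiBHEt3 (5 equiv), THF, −20 → 0 °C
Reagents that add atoms: none
Why: The first equivalents deprotonate the hydroxyl and the malonate C–H (the enolate resists hydride), and SN2 hydride attack at the oxirane CH2 then turns it into the C4 methyl group with retention at C4 (4R).

**Step 9**
Reactants: 12 3,4-diol
Product: 13 dibenzyl 2-[(1R,3R,4R,7E,11E)-3-acetoxy-4-hydroxy-4,8,12-trimethylcyclotetradeca-7,11-dien-1-yl]malonate
Conditions: Ac2O, pyridine, DMAP (cat.), CH2Cl2, 0 °C
Reagents that add atoms: acetic anhydride, CC(=O)OC(C)=O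
Why: Selective acylation of the secondary C3 hydroxyl installs the first acetate, leaves the hindered tertiary C4 hydroxyl free as the only directing group, and blocks δ-lactonisation of O3 onto C17 later.

**Step 10**
Reactants: 13 C3 acetate
Product: 15 dibenzyl 2-[(1R,3R,4R,7S,8R,11E)-3-acetoxy-4,7-epoxy-4,8,12-trimethyl-8-(triethylsilyloxy)cyclotetradec-11-en-1-yl]malonate (cis-tetrahydrofuran), via 7,8-epoxide 14 (not isolated)
Conditions: Hf(OtBu)4 (10 mol %), Yamamoto C2-symmetric bishydroxamic acid ligand (12 mol %, the antipode that gives the 7R,8R epoxide), cumene hydroperoxide, DMPU, toluene, 0 °C; then Et3SiOTf, 2,6-lutidine, CH2Cl2, −78 °C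
Reagents that add atoms: cumene hydroperoxide, CC(C)(OO)c1ccccc1; triethylsilyl trifluoromethanesulfonate, CC[Si](CC)(CC)OS(=O)(=O)C(F)(F)F
Why: The hafnium bishydroxamate epoxidation is directed by the bishomoallylic C4 hydroxyl, so only the 7,8-olefin is oxidised, under catalyst control to 7R,8R, and the silyl triflate then triggers 5-exo C–O closure at C7 with inversion (7S) while capping O8 (8R retained).

**Step 11**
Reactants: 15 tetrahydrofuran dibenzyl malonate
Product: 17 2-[(1R,3R,4R,7S,8R,11E)-3-acetoxy-4,7-epoxy-4,8,12-trimethyl-8-(triethylsilyloxy)cyclotetradec-11-en-1-yl]acrylic acid, via malonic acid 16 (not isolated)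
Conditions: Pd/C (10 %), 1,4-cyclohexadiene, EtOAc, rt; then (CH2O)n, Et2NH, EtOAc, 70 °C
Reagents that add atoms: formaldehyde (as paraformaldehyde), C=O
Why: Transfer hydrogenolysis removes both benzyl esters without reducing the trisubstituted olefin, and decarboxylative Mannich methylenation of the malonic acid gives the α-substituted acrylic acid without base that would cleave the acetate.

**Step 12**
Reactants: 17 acrylic acid
Product: 18 (11R,12R)-11,12-epoxide of 17
Conditions: D-fructose-derived Shi ketone (30 mol %), Oxone (2KHSO5·KHSO4·K2SO4), K2CO3, Bu4NHSO4, MeCN/CH2(OMe)2/aqueous buffer pH 10.5, 0 °C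
Reagents that add atoms: potassium peroxymonosulfate, [K+].[O-]S(=O)(=O)OO
Why: Shi epoxidation through the spiro dioxirane transition state oxidises the only remaining electron-rich olefin with reagent control to the 11R,12R epoxide, the acrylate double bond being too electron-poor to react.

**Step 13**
Reactants: 18 epoxy acid
Product: 21 target CNP0343714.4, via mixed acetic anhydride 19 (not isolated), via silyl-protected target 20 (not isolated)
Conditions: Ac2O, pyridine, CH2Cl2, 0 °C; then Co(salen)(OAc) (trivalent cobalt, 5 mol %; salen = N,N'-bis(3,5-di-tert-butylsalicylidene)cyclohexane-1,2-diaminate), Bu4NOAc (10 mol %), toluene, 50 °C, 5 mM; then HF·pyridine, MeCN, 0 °C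
Reagents that add atoms: acetic anhydride, CC(=O)OC(C)=O
Why: Proposed new method: an acetate-relayed isomerisation of an epoxy carboxylic–acetic mixed anhydride to an acetoxy lactone, in which cobalt-bound acetate opens the Lewis-acid-activated trisubstituted epoxide by SN2 attack at the less hindered C11 (inversion, giving 11S and the second acetate), the tertiary C12 alkoxide (12R retained) is acylated intramolecularly by the mixed anhydride through a seven-membered transition state to close the ε-lactone and release acetate as chain carrier, the closest known reactions being the alternating ring-opening copolymerisation of epoxides (limonene oxide included) with anhydrides under metal–salen carboxylate/onium catalysis and the onium-salt-catalysed addition of anhydrides to epoxides, neither yet used intramolecularly to form a lactone; fluoride finally frees O8.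

**Compound list**
1 | (5E,9E)-6,10,14-trimethylpentadeca-5,9,13-trien-2-one (farnesylacetone) | CC(=O)CC/C=C(\C)CC/C=C(\C)CCC=C(C)C | starting material
2 | (5E,9E)-13-bromo-14-hydroxy-6,10,14-trimethylpentadeca-5,9-dien-2-one (racemic) | CC(=O)CC/C=C(\C)CC/C=C(\C)CCC(Br)C(C)(C)O | intermediate
3 | (5E,9E)-13,14-epoxy-6,10,14-trimethylpentadeca-5,9-dien-2-one (racemic) | CC(=O)CC/C=C(\C)CC/C=C(\C)CCC1OC1(C)C | intermediate
4 | (5E,9E)-13,14-epoxy-6,10,14-trimethylpentadeca-1,5,9-trien-2-yl trifluoromethanesulfonate | C=C(OS(=O)(=O)C(F)(F)F)CC/C=C(\C)CC/C=C(\C)CCC1OC1(C)C | intermediate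
5 | (4E,8E)-4,8-dimethyl-12-(triflyloxy)trideca-4,8,12-trienal | C=C(OS(=O)(=O)C(F)(F)F)CC/C=C(\C)CC/C=C(\C)CCC=O | intermediate
6 | (formylmethylene)triphenylphosphorane | O=CC=P(c1ccccc1)(c1ccccc1)c1ccccc1 | starting material
7 | (2E,6E,10E)-6,10-dimethyl-14-(triflyloxy)pentadeca-2,6,10,14-tetraenal | C=C(OS(=O)(=O)C(F)(F)F)CC/C=C(\C)CC/C=C(\C)CC/C=C/C=O | intermediate
8 | dibenzyl malonate | O=C(CC(=O)OCc1ccccc1)OCc1ccccc1 | starting material
9 | dibenzyl 2-[(3R,6E,10E)-6,10-dimethyl-1-oxo-14-(triflyloxy)pentadeca-6,10,14-trien-3-yl]malonate | C=C(OS(=O)(=O)C(F)(F)F)CC/C=C(\C)CC/C=C(\C)CC[C@H](CC=O)C(C(=O)OCc1ccccc1)C(=O)OCc1ccccc1 | intermediate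
10 | dibenzyl 2-[(1R,3R,7E,11E)-3-hydroxy-8,12-dimethyl-4-methylidenecyclotetradeca-7,11-dien-1-yl]malonate | C=C1CC/C=C(\C)CC/C=C(\C)CC[C@H](C[C@H]1O)C(C(=O)OCc1ccccc1)C(=O)OCc1ccccc1 | intermediate
11 | (1R,3R,4S)-spiro-epoxide of 10 (oxirane spiro at C4, 3-hydroxy, 7E,11E) | [C@@]12(CO2)CC/C=C(\C)CC/C=C(\C)CC[C@H](C[C@H]1O)C(C(=O)OCc1ccccc1)C(=O)OCc1ccccc1 | intermediate
12 | dibenzyl 2-[(1R,3R,4R,7E,11E)-3,4-dihydroxy-4,8,12-trimethylcyclotetradeca-7,11-dien-1-yl]malonate | C[C@@]1(O)CC/C=C(\C)CC/C=C(\C)CC[C@H](C[C@H]1O)C(C(=O)OCc1ccccc1)C(=O)OCc1ccccc1 | intermediate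
13 | dibenzyl 2-[(1R,3R,4R,7E,11E)-3-acetoxy-4-hydroxy-4,8,12-trimethylcyclotetradeca-7,11-dien-1-yl]malonate | C[C@@]1(O)CC/C=C(\C)CC/C=C(\C)CC[C@H](C[C@H]1OC(C)=O)C(C(=O)OCc1ccccc1)C(=O)OCc1ccccc1 | intermediate
14 | (7R,8R)-7,8-epoxide of 13 | C[C@@]1(O)CC[C@H]2O[C@]2(C)CC/C=C(\C)CC[C@H](C[C@H]1OC(C)=O)C(C(=O)OCc1ccccc1)C(=O)OCc1ccccc1 | intermediate
15 | dibenzyl 2-[(1R,3R,4R,7S,8R,11E)-3-acetoxy-4,7-epoxy-4,8,12-trimethyl-8-(triethylsilyloxy)cyclotetradec-11-en-1-yl]malonate | O=C(OCc1ccccc1)C(C(=O)OCc1ccccc1)[C@H]1C[C@@H](OC(C)=O)[C@@]2(C)CC[C@H](O2)[C@](C)(O[Si](CC)(CC)CC)CC/C=C(\C)CC1 | intermediate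
16 | malonic acid corresponding to 15 (both benzyl esters removed) | OC(=O)C(C(=O)O)[C@H]1C[C@@H](OC(C)=O)[C@@]2(C)CC[C@H](O2)[C@](C)(O[Si](CC)(CC)CC)CC/C=C(\C)CC1 | intermediate
17 | 2-[(1R,3R,4R,7S,8R,11E)-3-acetoxy-4,7-epoxy-4,8,12-trimethyl-8-(triethylsilyloxy)cyclotetradec-11-en-1-yl]acrylic acid | C=C(C(=O)O)[C@H]1C[C@@H](OC(C)=O)[C@@]2(C)CC[C@H](O2)[C@](C)(O[Si](CC)(CC)CC)CC/C=C(\C)CC1 | intermediate
18 | (11R,12R)-11,12-epoxide of 17 | C=C(C(=O)O)[C@H]1C[C@@H](OC(C)=O)[C@@]2(C)CC[C@H](O2)[C@](C)(O[Si](CC)(CC)CC)CC[C@H]3O[C@]3(C)CC1 | intermediate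
19 | mixed anhydride of 18 with acetic acid | C=C(C(=O)OC(C)=O)[C@H]1C[C@@H](OC(C)=O)[C@@]2(C)CC[C@H](O2)[C@](C)(O[Si](CC)(CC)CC)CC[C@H]3O[C@]3(C)CC1 | intermediate
20 | 8-O-triethylsilyl ether of the target | C=C1C(=O)O[C@]2(C)CC[C@@H]1C[C@@H](OC(C)=O)[C@@]1(C)CC[C@H](O1)[C@](C)(O[Si](CC)(CC)CC)CC[C@@H]2OC(C)=O | intermediate
21 | CNP0343714.4, (1R,3R,4R,7S,8R,11S,12R)-3,11-diacetoxy-4,7-epoxy-8-hydroxy cembranoid with 17,12 ε-lactone and 15(16)-methylene | C=C1C(=O)O[C@]2(C)CC[C@@H]1C[C@@H](OC(C)=O)[C@@]1(C)CC[C@H](O1)[C@](C)(O)CC[C@@H]2OC(C)=O | target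

**Totals**
Total step count: 13. Longest linear sequence: 13 steps (1 → 21).

**Steps most likely to fail and fallbacks**

Step 6 (macrocyclisation and control of C3). If ligand control is poor, the fallback sets out from 9 and returns at 10. The chromium/nickel ring closure is run without chiral ligand to give the C3-epimeric macrocyclic allylic alcohols F1. Dess–Martin oxidation gives the macrocyclic α-methylene ketone F2. Reduction with the (S)-Me-CBS oxazaborolidine and BH3·SMe2 then sets 3R by reagent control and gives 10.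

Step 10 (site and face selectivity of the directed epoxidation). The fallback sets out from 13 and returns at 17; it masks the west olefin so that a Shi epoxidation can be used in the east.
- Et3SiOTf/2,6-lutidine converts 13 into the C4 triethylsilyl ether F3.
- Pd/C with 1,4-cyclohexadiene gives the malonic acid F4, and paraformaldehyde/Et2NH gives the acrylic acid F5.
- I2/NaHCO3 in MeCN closes the 11-iodo-17,12-lactone F6; only the 11,12-olefin can be reached by the acid.
- Shi epoxidation with the D-fructose-derived ketone gives the (7R,8R)-epoxy iodolactone F7.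
- Catalytic Et3SiOTf induces silyl-transfer 5-exo cyclisation to the tetrahydrofuran iodolactone F8, which carries O8 as the triethylsilyl ether.
- Zn/AcOH reopens the iodolactone by anti elimination to the (11E)-olefin and free acid, which is 17.

Step 13 (proposed new method; the main risks are attack at C12 instead of C11 and slow acetate opening). The fallback uses known chemistry, sets out from 17 and returns at 20. Epoxidation with the enantiomeric (L-fructose-derived) Shi ketone gives the (11S,12S)-epoxy acid F9. Catalytic camphorsulfonic acid in CH2Cl2 at 0 °C lets the carboxylic acid open the epoxide 7-exo at the tertiary C12 with inversion, giving the 11-hydroxy ε-lactone F10 (11S,12R). Ac2O/pyridine/DMAP acetylates O11 to give 20, which is desilylated with HF·pyridine as in step 13.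

**Further compounds**
F1 | step 6 | dibenzyl 2-[(1R,7E,11E)-3-hydroxy-8,12-dimethyl-4-methylidenecyclotetradeca-7,11-dien-1-yl]malonate, mixture of C3 epimers | C=C1CC/C=C(\C)CC/C=C(\C)CC[C@H](CC1O)C(C(=O)OCc1ccccc1)C(=O)OCc1ccccc1
F2 | step 6 | dibenzyl 2-[(1R,7E,11E)-8,12-dimethyl-4-methylidene-3-oxocyclotetradeca-7,11-dien-1-yl]malonate | C=C1CC/C=C(\C)CC/C=C(\C)CC[C@H](CC1=O)C(C(=O)OCc1ccccc1)C(=O)OCc1ccccc1
F3 | step 10 | 4-O-triethylsilyl ether of 13 | C[C@@]1(O[Si](CC)(CC)CC)CC/C=C(\C)CC/C=C(\C)CC[C@H](C[C@H]1OC(C)=O)C(C(=O)OCc1ccccc1)C(=O)OCc1ccccc1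
F4 | step 10 | malonic acid from F3 | C[C@@]1(O[Si](CC)(CC)CC)CC/C=C(\C)CC/C=C(\C)CC[C@H](C[C@H]1OC(C)=O)C(C(=O)O)C(=O)O
F5 | step 10 | 2-[(1R,3R,4R,7E,11E)-3-acetoxy-4,8,12-trimethyl-4-(triethylsilyloxy)cyclotetradeca-7,11-dien-1-yl]acrylic acid | C[C@@]1(O[Si](CC)(CC)CC)CC/C=C(\C)CC/C=C(\C)CC[C@H](C[C@H]1OC(C)=O)C(=C)C(=O)O
F6 | step 10 | 11-iodo-17,12-lactone of F5 (trans iodolactone, configuration at C11 and C12 not relevant) | C[C@@]1(O[Si](CC)(CC)CC)CC/C=C(\C)CCC(I)C2(C)CC[C@H](C[C@H]1OC(C)=O)C(=C)C(=O)O2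
F7 | step 10 | (7R,8R)-7,8-epoxide of F6 | C[C@@]1(O[Si](CC)(CC)CC)CC[C@H]3O[C@]3(C)CCC(I)C2(C)CC[C@H](C[C@H]1OC(C)=O)C(=C)C(=O)O2
F8 | step 10 | 4,7-epoxy (7S,8R) 8-O-triethylsilyl 11-iodo-17,12-lactone | C=C1C(=O)OC2(C)CC[C@@H]1C[C@@H](OC(C)=O)[C@@]1(C)CC[C@H](O1)[C@](C)(O[Si](CC)(CC)CC)CCC2I
F9 | step 13 | (11S,12S)-11,12-epoxide of 17 | C=C(C(=O)O)[C@H]1C[C@@H](OC(C)=O)[C@@]2(C)CC[C@H](O2)[C@](C)(O[Si](CC)(CC)CC)CC[C@@H]3O[C@@]3(C)CC1
F10 | step 13 | 11-O-deacetyl derivative of 20 (11S-hydroxy ε-lactone) | C=C1C(=O)O[C@]2(C)CC[C@@H]1C[C@@H](OC(C)=O)[C@@]1(C)CC[C@H](O1)[C@](C)(O[Si](CC)(CC)CC)CC[C@@H]2O
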